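**Assumption:** the SMILES is read as the (2S,3R) enantiomer, which is the 2,3-trans dihydrobenzofuran (aryl and CH2OH on opposite faces).

## Retrosynthetic overview

1. The dihydrofuran ring is the only ring made and it is closed last: acid removes all acetal protecting groups from an open 1,3-diol and the ortho phenol captures the 4-hydroxybenzylic cation to give the trans ring.
2. The diol comes from an Evans syn-aldol between the lower-half arylacetyl oxazolidinone and the upper-half MOM-protected syringaldehyde, followed by LiBH4 cleavage; this aldol is the late fragment union and sets C3.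
3. The arylacetyl imide comes from a Pd-catalysed arylation of the zinc enolate of a bromoacetyl oxazolidinone with the lower-half aryl bromide; the auxiliary arm is built from L-valinol, diethyl carbonate and bromoacetyl bromide.
4. The aryl bromide comes from 2-bromophenol and acetyl chloride (Fries acylation, Cu-methoxylation, bromination, ketal, MOM); the aldehyde comes from p-cresol (dibromination, double Cu-methoxylation, DDQ oxidation, MOM).
5. Both benzene rings are bought; the oxazolidinone and dioxolane rings are temporary.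

## Route

**Step 1**
Reactants: 1 4-methylphenol (p-cresol)
Product: 2 2,6-dibromo-4-methylphenol
Conditions: Br2 (2.05 equiv), AcOH, 0 °C → rt
Reagents that add atoms: bromine, BrBr
Why: Electrophilic aromatic bromination; the para position is blocked by methyl, so both ortho positions of the phenol are brominated.

**Step 2**
Reactants: 2 2,6-dibromo-4-methylphenol
Product: 3 2,6-dimethoxy-4-methylphenol
Conditions: NaOMe (6 equiv, 25% in MeOH), CuBr (15 mol %), DMF, 110 °C; aq. HCl work-up
Reagents that add atoms: sodium methoxide, [Na+].[O-]C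
Why: Ullmann-type CuBr-catalysed methoxylation of an ortho-bromophenoxide, the standard route to syringyl systems from dibromophenols.

**Step 3**
Reactants: 3 2,6-dimethoxy-4-methylphenol
Product: 5 4-hydroxy-3,5-dimethoxybenzaldehyde (syringaldehyde), via dimethyl acetal 4 (not isolated)
Conditions: DDQ (2.1 equiv), MeOH, 0 °C → rt; then 1 M HCl (aq), rt
Reagents that add atoms: water, O
Why: Quinone dehydrogenation: DDQ oxidises the 2,6-disubstituted p-cresol twice through quinone methides that methanol traps, and the resulting acetal is hydrolysed to the aldehyde.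

**Step 4**
Reactants: 5 4-hydroxy-3,5-dimethoxybenzaldehyde
Product: 6 3,5-dimethoxy-4-(methoxymethoxy)benzaldehyde
Conditions: MOMCl (1.3 equiv), K2CO3, DMF, 0 °C → rt
Reagents that add atoms: chloromethyl methyl ether, COCCl
Why: Williamson-type O-alkylation gives a MOM ether that survives boron enolate and hydride chemistry and is removed by acid in the last step.

**Step 5**
Reactants: 7 2-bromophenol; 8 acetyl chloride (1.2 equiv)
Product: 10 1-(3-bromo-4-hydroxyphenyl)ethan-1-one, via 2-bromophenyl acetate 9 (not isolated)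
Conditions: TfOH (neat, 5 equiv), 0 °C → rt
Reagents that add atoms: none
Why: O-acylation followed by Fries rearrangement in triflic acid, which is para-selective at room temperature and so places the acetyl group para to the hydroxyl.

**Step 6**
Reactants: 10 1-(3-bromo-4-hydroxyphenyl)ethan-1-one
Product: 11 1-(4-hydroxy-3-methoxyphenyl)ethan-1-one (acetovanillone)
Conditions: NaOMe (5 equiv), CuBr (15 mol %), DMF/MeOH, 110 °C; aq. HCl work-up
Reagents that add atoms: sodium methoxide, [Na+].[O-]C
Why: Ullmann-type methoxylation; the phenoxide deactivates the para ketone towards aldol chemistry while the ortho bromide is displaced.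

**Step 7**
Reactants: 11 1-(4-hydroxy-3-methoxyphenyl)ethan-1-one
Product: 12 1-(3-bromo-4-hydroxy-5-methoxyphenyl)ethan-1-one
Conditions: NBS (1.05 equiv), MeCN, 0 °C → rt
Reagents that add atoms: N-bromosuccinimide, O=C1CCC(=O)N1Br
Why: Electrophilic aromatic bromination at the only free position ortho to the phenol, which is far faster than ketone α-bromination without acid.

**Step 8**
Reactants: 12 1-(3-bromo-4-hydroxy-5-methoxyphenyl)ethan-1-one
Product: 13 2-bromo-6-methoxy-4-(2-methyl-1,3-dioxolan-2-yl)phenol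
Conditions: HOCH2CH2OH (5 equiv), TsOH·H2O (5 mol %), toluene, reflux (Dean–Stark); Et3N quench
Reagents that add atoms: ethylene glycol, OCCO
Why: Acid-catalysed ketalisation with azeotropic water removal masks the methyl ketone against enolisation, zinc enolate addition and LiBH4.

**Step 9**
Reactants: 13 2-bromo-6-methoxy-4-(2-methyl-1,3-dioxolan-2-yl)phenol
Product: 14 2-[3-bromo-5-methoxy-4-(methoxymethoxy)phenyl]-2-methyl-1,3-dioxolane
Conditions: MOMCl (1.3 equiv), K2CO3, DMF, 0 °C → rt
Reagents that add atoms: chloromethyl methyl ether, COCCl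
Why: Williamson-type MOM protection under basic conditions that leave the dioxolane intact.

**Step 10**
Reactants: 15 (S)-2-amino-3-methylbutan-1-ol (L-valinol)
Product: 16 (4S)-4-(propan-2-yl)-1,3-oxazolidin-2-one
Conditions: (EtO)2CO (1.1 equiv), K2CO3 (10 mol %), 130 °C, EtOH distilled off
Reagents that add atoms: diethyl carbonate, CCOC(=O)OCC
Why: Double transacylation (carbamate formation then cyclisation) gives the Evans auxiliary; the stereocentre comes unchanged from L-valinol.

**Step 11**
Reactants: 16 (4S)-4-(propan-2-yl)-1,3-oxazolidin-2-one; 17 bromoacetyl bromide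
Product: 19 (4S)-3-(bromoacetyl)-4-(propan-2-yl)-1,3-oxazolidin-2-one, via N-lithio oxazolidinone 18 (not isolated)
Conditions: n-BuLi (1.0 equiv), THF, −78 °C; then 17, −78 → 0 °C
Reagents that add atoms: none
Why: N-acylation of the lithiated oxazolidinone by the more reactive acyl bromide terminus.

**Step 12**
Reactants: 19 (4S)-3-(bromoacetyl)-4-(propan-2-yl)-1,3-oxazolidin-2-one; 14 2-[3-bromo-5-methoxy-4-(methoxymethoxy)phenyl]-2-methyl-1,3-dioxolane
Product: 21 (4S)-3-{[3-methoxy-2-(methoxymethoxy)-5-(2-methyl-1,3-dioxolan-2-yl)phenyl]acetyl}-4-(propan-2-yl)-1,3-oxazolidin-2-one, via bromozinc enolate 20 (not isolated)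
Conditions: Zn dust (TMSCl-activated), THF, rt; then 14, Pd(dba)2 (3 mol %), P(t-Bu)3 (3 mol %), THF, rt → 50 °C
Reagents that add atoms: none
Why: Reformatsky reagent formation followed by Negishi-type α-arylation with zerovalent palladium; the neutral zinc enolate tolerates the imide, MOM and ketal groups.

**Step 13**
Reactants: 21 the arylacetyl imide; 6 3,5-dimethoxy-4-(methoxymethoxy)benzaldehyde
Product: 24 (4S)-3-{(2S,3S)-3-[3,5-dimethoxy-4-(methoxymethoxy)phenyl]-3-hydroxy-2-[3-methoxy-2-(methoxymethoxy)-5-(2-methyl-1,3-dioxolan-2-yl)phenyl]propanoyl}-4-(propan-2-yl)-1,3-oxazolidin-2-one, via Z-boron enolate 22 (not isolated), via boron aldolate 23 (not isolated)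
Conditions: n-Bu2BOTf (1.2 equiv), i-Pr2NEt (1.4 equiv), CH2Cl2, −78 → 0 °C; 6, −78 → 0 °C; then pH 7 buffer, MeOH, 30% H2O2, 0 °C
Reagents that add atoms: none
Why: Evans syn-aldol: the Z-boron enolate reacts through a Zimmerman–Traxler chair with the auxiliary carbonyl turned away from the enolate oxygen, so the aldehyde adds opposite the 4-isopropyl group and the α-carbon (future C3) is set as S and the carbinol as S.

**Step 14**
Reactants: 24 the syn-aldol adduct
Product: 25 (1S,2R)-1-[3,5-dimethoxy-4-(methoxymethoxy)phenyl]-2-[3-methoxy-2-(methoxymethoxy)-5-(2-methyl-1,3-dioxolan-2-yl)phenyl]propane-1,3-diol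
Conditions: LiBH4 (2.5 equiv), H2O (1 equiv), THF, 0 °C
Reagents that add atoms: none
Why: Reductive cleavage of the N-acyl oxazolidinone to the primary alcohol without touching either stereocentre; the α-centre descriptor changes from S to R only because the CIP priorities change.

**Step 15**
Reactants: 25 the protected 1,3-diol
Product: 26 1-[(2S,3R)-2-(4-hydroxy-3,5-dimethoxyphenyl)-3-(hydroxymethyl)-7-methoxy-2,3-dihydro-1-benzofuran-5-yl]ethan-1-one
Conditions: 3 M HCl (aq)/MeOH 1:9, 40 °C
Reagents that add atoms: none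
Why: Acetal cleavage frees both phenols and the ketone, and the 4-hydroxybenzylic alcohol ionises to a quinone-methide-type cation that the ortho phenol captures reversibly (SN1, 5-membered ring closure). C3 (R) is untouched and C2 settles as S in the thermodynamically preferred 2,3-trans ring.

## Compound list

1 | 4-methylphenol (p-cresol) | Cc1ccc(O)cc1 | starting material
2 | 2,6-dibromo-4-methylphenol | Cc1cc(Br)c(O)c(Br)c1 | intermediate
3 | 2,6-dimethoxy-4-methylphenol | COc1cc(C)cc(OC)c1O | intermediate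
4 | 4-(dimethoxymethyl)-2,6-dimethoxyphenol (not isolated) | COC(OC)c1cc(OC)c(O)c(OC)c1 | intermediate
5 | 4-hydroxy-3,5-dimethoxybenzaldehyde (syringaldehyde) | COc1cc(C=O)cc(OC)c1O | intermediate
6 | 3,5-dimethoxy-4-(methoxymethoxy)benzaldehyde | COCOc1c(OC)cc(C=O)cc1OC | intermediate
7 | 2-bromophenol | Oc1ccccc1Br | starting material
8 | acetyl chloride | CC(Cl)=O | starting material
9 | 2-bromophenyl acetate (not isolated) | CC(=O)Oc1ccccc1Br | intermediate
10 | 1-(3-bromo-4-hydroxyphenyl)ethan-1-one | CC(=O)c1ccc(O)c(Br)c1 | intermediate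
11 | 1-(4-hydroxy-3-methoxyphenyl)ethan-1-one (acetovanillone) | CC(=O)c1ccc(O)c(OC)c1 | intermediate
12 | 1-(3-bromo-4-hydroxy-5-methoxyphenyl)ethan-1-one | CC(=O)c1cc(Br)c(O)c(OC)c1 | intermediate
13 | 2-bromo-6-methoxy-4-(2-methyl-1,3-dioxolan-2-yl)phenol | CC1(OCCO1)c2cc(Br)c(O)c(OC)c2 | intermediate
14 | 2-[3-bromo-5-methoxy-4-(methoxymethoxy)phenyl]-2-methyl-1,3-dioxolane | COCOc1c(Br)cc(cc1OC)C2(C)OCCO2 | intermediate
15 | (S)-2-amino-3-methylbutan-1-ol (L-valinol) | CC(C)[C@H](N)CO | starting material
16 | (4S)-4-(propan-2-yl)-1,3-oxazolidin-2-one | CC(C)[C@H]1COC(=O)N1 | intermediate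
17 | bromoacetyl bromide | BrCC(Br)=O | starting material
18 | N-lithio-(4S)-4-(propan-2-yl)-1,3-oxazolidin-2-one (not isolated) | CC(C)[C@H]1COC(=O)N1[Li] | intermediate
19 | (4S)-3-(bromoacetyl)-4-(propan-2-yl)-1,3-oxazolidin-2-one | CC(C)[C@H]1COC(=O)N1C(=O)CBr | intermediate
20 | bromo{2-oxo-2-[(4S)-2-oxo-4-(propan-2-yl)-1,3-oxazolidin-3-yl]ethyl}zinc (not isolated) | CC(C)[C@H]1COC(=O)N1C(=O)C[Zn]Br | intermediate
21 | (4S)-3-{[3-methoxy-2-(methoxymethoxy)-5-(2-methyl-1,3-dioxolan-2-yl)phenyl]acetyl}-4-(propan-2-yl)-1,3-oxazolidin-2-one | COCOc1c(OC)cc(cc1CC(=O)N2[C@@H](C(C)C)COC2=O)C3(C)OCCO3 | intermediate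
22 | (Z)-dibutylboron enolate of 21 (not isolated) | CCCCB(CCCC)O/C(=C\c1cc(cc(OC)c1OCOC)C2(C)OCCO2)N3[C@@H](C(C)C)COC3=O | intermediate
23 | O-dibutylboryl aldolate of 24 (not isolated) | O=C(N1[C@@H](C(C)C)COC1=O)[C@H]([C@H](OB(CCCC)CCCC)c2cc(OC)c(OCOC)c(OC)c2)c3cc(cc(OC)c3OCOC)C4(C)OCCO4 | intermediate
24 | (4S)-3-{(2S,3S)-3-[3,5-dimethoxy-4-(methoxymethoxy)phenyl]-3-hydroxy-2-[3-methoxy-2-(methoxymethoxy)-5-(2-methyl-1,3-dioxolan-2-yl)phenyl]propanoyl}-4-(propan-2-yl)-1,3-oxazolidin-2-one | O=C(N1[C@@H](C(C)C)COC1=O)[C@H]([C@H](O)c2cc(OC)c(OCOC)c(OC)c2)c3cc(cc(OC)c3OCOC)C4(C)OCCO4 | intermediate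
25 | (1S,2R)-1-[3,5-dimethoxy-4-(methoxymethoxy)phenyl]-2-[3-methoxy-2-(methoxymethoxy)-5-(2-methyl-1,3-dioxolan-2-yl)phenyl]propane-1,3-diol | OC[C@H]([C@H](O)c1cc(OC)c(OCOC)c(OC)c1)c2cc(cc(OC)c2OCOC)C3(C)OCCO3 | intermediate
26 | 1-[(2S,3R)-2-(4-hydroxy-3,5-dimethoxyphenyl)-3-(hydroxymethyl)-7-methoxy-2,3-dihydro-1-benzofuran-5-yl]ethan-1-one | COc1cc([C@H]2Oc3c(OC)cc(C(C)=O)cc3[C@@H]2CO)cc(OC)c1O | target

## Step count and weak points

Total step count: 15 (steps 1–4 aldehyde arm, steps 5–9 aryl bromide arm, steps 10–11 auxiliary arm, steps 12–15 after the arms meet).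
Longest linear sequence: 9 steps (7 → 10 → 11 → 12 → 13 → 14 → 21 → 24 → 25 → 26).

The three steps most likely to fail:

**Step 12 (arylation of the imide zinc enolate).** The zinc enolate of an acyl oxazolidinone may decompose or couple sluggishly with the ortho-substituted, electron-rich bromide. The fallback sets out from 14 and installs the two-carbon unit as a simple ester before the auxiliary. Coupling of 14 with the Reformatsky reagent BrZnCH2CO2Et under Pd(dba)2/P(t-Bu)3 in THF gives ethyl [3-methoxy-2-(methoxymethoxy)-5-(2-methyl-1,3-dioxolan-2-yl)phenyl]acetate F3. Saponification with LiOH in THF/H2O gives [3-methoxy-2-(methoxymethoxy)-5-(2-methyl-1,3-dioxolan-2-yl)phenyl]acetic acid F4. Activation with t-BuCOCl and Et3N in THF at −20 °C gives the mixed pivalic anhydride F5, which acylates 18 (made from 16 and n-BuLi as in step 11) and comes back to the route at 21.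

**Step 15 (one-pot deprotection and ring closure).** Methanol capture of the cation, loss of the hydroxymethyl group as formaldehyde, or incomplete equilibration to trans could erode the yield. The fallback sets out from 25, masks the primary alcohol and turns the benzylic alcohol into a leaving group. Ac2O, pyridine and DMAP give (1S,2R)-1-[3,5-dimethoxy-4-(methoxymethoxy)phenyl]-2-[3-methoxy-2-(methoxymethoxy)-5-(2-methyl-1,3-dioxolan-2-yl)phenyl]propane-1,3-diyl diacetate F6. TFA in CH2Cl2 at 0 °C followed by aqueous work-up removes the MOM groups and the ketal, ionises the benzylic acetate and closes the ring in a non-nucleophilic medium to give [(2S,3R)-5-acetyl-2-(4-hydroxy-3,5-dimethoxyphenyl)-7-methoxy-2,3-dihydro-1-benzofuran-3-yl]methyl acetate F7. K2CO3 in MeOH removes the acetate and comes back to the route at 26.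

**Step 3 (DDQ oxidation of the electron-rich cresol).** Over-oxidation or quinone-methide dimerisation is possible. The fallback sets out from 2 and oxidises the side chain before the methoxy groups are introduced. Side-chain bromination with Br2 (2 equiv) in 1,2-dichlorobenzene at 150–160 °C gives 2,6-dibromo-4-(dibromomethyl)phenol F1, which is hydrolysed in the same pot with water at 100 °C to 3,5-dibromo-4-hydroxybenzaldehyde F2. Double methoxylation of F2 with NaOMe and CuBr in DMF at 110 °C comes back to the route at 5.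

## Further compounds

F1 | step 3 | 2,6-dibromo-4-(dibromomethyl)phenol | BrC(Br)c1cc(Br)c(O)c(Br)c1
F2 | step 3 | 3,5-dibromo-4-hydroxybenzaldehyde | O=Cc1cc(Br)c(O)c(Br)c1
F3 | step 12 | ethyl [3-methoxy-2-(methoxymethoxy)-5-(2-methyl-1,3-dioxolan-2-yl)phenyl]acetate | CCOC(=O)Cc1cc(cc(OC)c1OCOC)C2(C)OCCO2
F4 | step 12 | [3-methoxy-2-(methoxymethoxy)-5-(2-methyl-1,3-dioxolan-2-yl)phenyl]acetic acid | OC(=O)Cc1cc(cc(OC)c1OCOC)C2(C)OCCO2
F5 | step 12 | [3-methoxy-2-(methoxymethoxy)-5-(2-methyl-1,3-dioxolan-2-yl)phenyl]acetic 2,2-dimethylpropanoic anhydride | CC(C)(C)C(=O)OC(=O)Cc1cc(cc(OC)c1OCOC)C2(C)OCCO2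
F6 | step 15 | (1S,2R)-1-[3,5-dimethoxy-4-(methoxymethoxy)phenyl]-2-[3-methoxy-2-(methoxymethoxy)-5-(2-methyl-1,3-dioxolan-2-yl)phenyl]propane-1,3-diyl diacetate | CC(=O)OC[C@H]([C@H](OC(C)=O)c1cc(OC)c(OCOC)c(OC)c1)c2cc(cc(OC)c2OCOC)C3(C)OCCO3
F7 | step 15 | [(2S,3R)-5-acetyl-2-(4-hydroxy-3,5-dimethoxyphenyl)-7-methoxy-2,3-dihydro-1-benzofuran-3-yl]methyl acetate | COc1cc([C@H]2Oc3c(OC)cc(C(C)=O)cc3[C@@H]2COC(C)=O)cc(OC)c1O
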